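The cyclohexane ring is disconnected by a Diels–Alder reaction. A threonine-derived butenolide carrying a 1-ethoxyvinyl group (the diene C13=C14–C1=C10, eunicellane numbering) adds methacrolein (C11=C12). This forms the C12–C13 bond and the bond from ring-fusion carbon C10 to the future carbinol carbon C11 in one operation. The step exploits the 1,4-relationship, within the cyclohexane ring (C1, C10–C14), of oxygen-bearing C11 and side-chain-bearing C14, with C1 and C10 shared with the oxolane ring (O, C2, C1, C10, C9). The butenolide later becomes that oxolane, the C14 ketone carries the propanoate, and a Nozaki–Hiyama–Kishi closure gives the oxonane.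

Key step: step 6

Remark: skeleton atoms are numbered as in the eunicellanes (C2–O–C9 ether bridge, ring fusion C1/C10, carbinol C11, lactone carbonyl C16, exocyclic methylene C7=C19); all stereochemical outcomes below are expectations by analogy, not measured results.

Step 1
Reactants: 1 O-tert-butyl-D-threonine
Product: 2 (2R,3S)-2-acetoxy-3-tert-butoxybutanoic acid
Conditions: NaNO2, AcOH, 15 °C to rt
Reagents that add atoms: acetic acid, CC(=O)O
Why: Diazotisation of the α-amino acid (van Slyke-type deamination) in acetic acid should replace nitrogen by acetate with net retention through double inversion via the α-lactone, so the 2R centre (future C2) is kept.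

Step 2
Reactants: 2 (2R,3S)-2-acetoxy-3-tert-butoxybutanoic acid
Product: 3 methyl (2R,3S)-2-acetoxy-3-tert-butoxybutanoate
Conditions: MeI, KHCO3, DMF, rt
Reagents that add atoms: iodomethane, CI
Why: SN2 O-alkylation of the carboxylate gives the ester acceptor for the next step under conditions too mild to disturb the α-acyloxy stereocentre.

Step 3
Reactants: 3 methyl (2R,3S)-2-acetoxy-3-tert-butoxybutanoate
Product: 4 (5R)-5-[(1S)-1-tert-butoxyethyl]-4-hydroxyfuran-2(5H)-one
Conditions: LiN(SiMe3)2 (2.2 equiv), THF, −78 to 0 °C; aq HCl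
Reagents that add atoms: none
Why: Dieckmann condensation of the acetate enolate onto the methyl ester should close the tetronic acid, kinetic deprotonation at −78 °C taking place at the acetate methyl and not at the hindered α-CH, so that the future C2 centre is retained.

Step 4
Reactants: 4 (5R)-5-[(1S)-1-tert-butoxyethyl]-4-hydroxyfuran-2(5H)-one
Product: 5 (2R)-2-[(1S)-1-tert-butoxyethyl]-5-oxo-2,5-dihydrofuran-3-yl trifluoromethanesulfonate
Conditions: Tf2O, i-Pr2NEt, CH2Cl2, −78 °C
Reagents that add atoms: trifluoromethanesulfonic anhydride, O=S(=O)(OS(=O)(=O)C(F)(F)F)C(F)(F)F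
Why: O-sulfonylation of the vinylogous acid gives the enol triflate that activates C1 for cross-coupling.

Step 5
Reactants: 5 (2R)-2-[(1S)-1-tert-butoxyethyl]-5-oxo-2,5-dihydrofuran-3-yl trifluoromethanesulfonate; 6 tributyl(1-ethoxyvinyl)stannane
Product: 7 (5S)-5-[(1S)-1-tert-butoxyethyl]-4-(1-ethoxyvinyl)furan-2(5H)-one
Conditions: Pd(PPh3)4 (5 mol%), LiCl, THF, 60 °C
Reagents that add atoms: none
Why: Stille cross-coupling of the electron-poor enol triflate with the α-alkoxyvinylstannane should install C14 and C13 as a 2-ethoxy-1,3-diene (C13=C14–C1=C10) conjugated to the butenolide.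

Step 6
Reactants: 7 (5S)-5-[(1S)-1-tert-butoxyethyl]-4-(1-ethoxyvinyl)furan-2(5H)-one; 8 methacrolein
Product: 9 4-ethoxy-7-formyl-7-methyl-3-[(1S)-1-tert-butoxyethyl]-5,6,7,7a-tetrahydroisobenzofuran-1(3H)-one
Conditions: methacrolein (5 equiv), BHT (cat.), toluene, 80 °C, sealed tube, no Lewis acid
Reagents that add atoms: none
Why: A normal-electron-demand Diels–Alder cycloaddition, concerted but asynchronous, in which the enol-ether terminus C13 bonds to the β-carbon of the enal (C12) ahead of the C10–C11 bond. The closest known reaction types are the cycloadditions of 2-alkoxy- and 2-silyloxy-1,3-dienes and of 4-vinylbutenolides with enals. The cyclohexene ring (C1, C10, C11, C12, C13, C14) is closed by [4+2] cycloaddition and no other ring is formed. C10 is controlled by the C2 stereocentre, the dienophile adding to the butenolide face anti to the 1-tert-butoxyethyl group, and C11 by the endo (Alder) orientation of the formyl group, which places CHO cis to C9 (the outside substituent of the diene) and so marks the position of the later C11 oxygen. The step needs regioselectivity, which the ethoxy donor on C14 secures (C11 ends 1,4 to C14), π-facial and endo selectivity as just described, and chemoselectivity over hetero-Diels–Alder addition of the enal to the enol ether, which the moderate temperature and the absence of a Lewis acid should secure.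

Step 7
Reactants: 9 4-ethoxy-7-formyl-7-methyl-3-[(1S)-1-tert-butoxyethyl]-5,6,7,7a-tetrahydroisobenzofuran-1(3H)-one
Product: 10 7-formyl-7-methyl-3-[(1S)-1-tert-butoxyethyl]hexahydroisobenzofuran-1,4-dione (cis-fused)
Conditions: 1 M HCl, THF, 0 °C to rt
Reagents that add atoms: water, O
Why: Acid hydrolysis of the enol ether gives the C14 ketone and, through reversible acid-catalysed enolisation, the thermodynamically preferred cis ring fusion with C14 trans to the C2 side chain, which sets C1.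

Step 8
Reactants: 10 7-formyl-7-methyl-3-[(1S)-1-tert-butoxyethyl]hexahydroisobenzofuran-1,4-dione
Product: 11 7-formyl-7-methyl-1-oxo-3-[(1S)-1-tert-butoxyethyl]-1,3,3a,6,7,7a-hexahydroisobenzofuran-4-yl trifluoromethanesulfonate
Conditions: KN(SiMe3)2, THF, −78 °C; then PhNTf2
Reagents that add atoms: N-phenylbis(trifluoromethanesulfonimide), O=S(=O)(N(c1ccccc1)S(=O)(=O)C(F)(F)F)C(F)(F)F
Why: Kinetic enolisation at the C13 methylene rather than the C1 methine and O-triflation should give the less substituted enol triflate (C13=C14), the aldehyde having no α-hydrogen.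

Step 9
Reactants: 11 7-formyl-7-methyl-1-oxo-3-[(1S)-1-tert-butoxyethyl]-1,3,3a,6,7,7a-hexahydroisobenzofuran-4-yl trifluoromethanesulfonate
Product: 12 7-(formyloxy)-7-methyl-1-oxo-3-[(1S)-1-tert-butoxyethyl]-1,3,3a,6,7,7a-hexahydroisobenzofuran-4-yl trifluoromethanesulfonate
Conditions: m-CPBA, NaHCO3, CH2Cl2, 0 °C to rt
Reagents that add atoms: 3-chloroperbenzoic acid, OOC(=O)c1cccc(Cl)c1
Why: Baeyer–Villiger oxidation of the α-quaternary aldehyde, the tertiary carbon migrating with retention, turns the formyl group into the formate of the C11 carbinol, while the electron-poor enol triflate is inert to the peracid.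

Step 10
Reactants: 13 methyl propiolate
Product: 14 methyl 2-(tributylstannyl)acrylate
Conditions: Bu3SnH, Pd(PPh3)4 (2 mol%), THF, 0 °C
Reagents that add atoms: tributyltin hydride, CCCC[SnH](CCCC)CCCC
Why: Palladium-catalysed hydrostannation of the alkynoate is α-selective and gives the 1-(methoxycarbonyl)vinylstannane.

Step 11
Reactants: 12 7-(formyloxy)-7-methyl-1-oxo-3-[(1S)-1-tert-butoxyethyl]-1,3,3a,6,7,7a-hexahydroisobenzofuran-4-yl trifluoromethanesulfonate; 14 methyl 2-(tributylstannyl)acrylate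
Product: 15 methyl 2-[7-(formyloxy)-7-methyl-1-oxo-3-[(1S)-1-tert-butoxyethyl]-1,3,3a,6,7,7a-hexahydroisobenzofuran-4-yl]prop-2-enoate
Conditions: Pd(PPh3)4 (10 mol%), CuI (20 mol%), LiCl, DMF, 50 °C
Reagents that add atoms: none
Why: Copper-assisted Stille coupling of the cyclohexenyl triflate with the hindered 1-substituted vinylstannane joins C14 to C15 and delivers C16 at the acid oxidation level.

Step 12
Reactants: 15 methyl 2-[7-(formyloxy)-7-methyl-1-oxo-3-[(1S)-1-tert-butoxyethyl]-1,3,3a,6,7,7a-hexahydroisobenzofuran-4-yl]prop-2-enoate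
Product: 17 2-[7-hydroxy-7-methyl-1-oxo-3-[(1S)-1-tert-butoxyethyl]-1,3,3a,6,7,7a-hexahydroisobenzofuran-4-yl]prop-2-enoic acid, via seco diacid 16 (not isolated)
Conditions: LiOH, THF/H2O, rt; then 1 M HCl to pH 2
Reagents that add atoms: lithium hydroxide, [Li+].[OH-]
Why: Saponification cleaves the methyl ester and the formate and opens the γ-lactone, which should re-close on acidification because 5-exo lactonisation is faster than δ-lactonisation by the acrylic acid, giving the free acid needed for carboxylate-directed hydrogenation.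

Step 13
Reactants: 17 2-[7-hydroxy-7-methyl-1-oxo-3-[(1S)-1-tert-butoxyethyl]-1,3,3a,6,7,7a-hexahydroisobenzofuran-4-yl]prop-2-enoic acid
Product: 18 (2R)-2-[7-hydroxy-7-methyl-1-oxo-3-[(1S)-1-tert-butoxyethyl]-1,3,3a,6,7,7a-hexahydroisobenzofuran-4-yl]propanoic acid
Conditions: Ru(OAc)2[(R)-BINAP] (1 mol%), H2 (50 atm), MeOH, rt
Reagents that add atoms: none
Why: Noyori asymmetric hydrogenation of the 2-substituted acrylic acid reduces only the carboxylate-bound α,β-double bond and sets C15 under catalyst control, the (R)-ligand being expected to give 15R by analogy with 2-arylacrylic acids.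

Step 14
Reactants: 18 (2R)-2-[7-hydroxy-7-methyl-1-oxo-3-[(1S)-1-tert-butoxyethyl]-1,3,3a,6,7,7a-hexahydroisobenzofuran-4-yl]propanoic acid
Product: 19 (2R)-2-[7-hydroxy-7-methyl-1-oxo-3-[(1S)-1-tert-butoxyethyl]octahydroisobenzofuran-4-yl]propanoic acid
Conditions: [Ir(cod)(PCy3)(py)]PF6 (5 mol%), H2 (1 atm), CH2Cl2, rt
Reagents that add atoms: none
Why: Hydroxyl-directed hydrogenation of the homoallylic C13=C14 bond delivers hydrogen from the face of the tertiary C11 hydroxyl, so H14 ends cis to that hydroxyl and the C15 chain trans to it, which sets C14.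

Step 15
Reactants: 19 (2R)-2-[7-hydroxy-7-methyl-1-oxo-3-[(1S)-1-tert-butoxyethyl]octahydroisobenzofuran-4-yl]propanoic acid
Product: 20 (2R)-2-[1,7-dihydroxy-7-methyl-3-[(1S)-1-tert-butoxyethyl]octahydroisobenzofuran-4-yl]propanoic acid (lactol, anomers)
Conditions: i-Bu2AlH (3.3 equiv), CH2Cl2, −78 °C; aq KNaC4H4O6
Reagents that add atoms: none
Why: Partial hydride reduction of the γ-lactone stops at the lactol at −78 °C, the carboxylic acid being masked in the flask as its aluminium carboxylate.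

Step 16
Reactants: 20 (2R)-2-[1,7-dihydroxy-7-methyl-3-[(1S)-1-tert-butoxyethyl]octahydroisobenzofuran-4-yl]propanoic acid; 21 (2-bromoallyl)trimethylsilane
Product: 22 (2R)-2-[1-(2-bromoprop-2-enyl)-7-hydroxy-7-methyl-3-[(1S)-1-tert-butoxyethyl]octahydroisobenzofuran-4-yl]propanoic acid
Conditions: BF3·OEt2, CH2Cl2, −78 to −30 °C
Reagents that add atoms: none
Why: Hosomi–Sakurai allylation of the oxocarbenium ion at C9 brings in C8, C7 and C19 with the bromoalkene, the allylsilane attacking the convex face anti to the cis-fused cyclohexane and its quaternary C11, which gives the 2,9-cis oxolane.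

Step 17
Reactants: 22 (2R)-2-[1-(2-bromoprop-2-enyl)-7-hydroxy-7-methyl-3-[(1S)-1-tert-butoxyethyl]octahydroisobenzofuran-4-yl]propanoic acid
Product: 24 (2R)-2-[1-(2-bromoprop-2-enyl)-7-hydroxy-3-[(1S)-1-hydroxyethyl]-7-methyloctahydroisobenzofuran-4-yl]propanoic acid, via tris(trimethylsilyl) derivative 23 (not isolated)
Conditions: Me3SiOTf, 2,6-lutidine, CH2Cl2, 0 °C; then MeOH, citric acid
Reagents that add atoms: none
Why: Silyl-triflate-mediated cleavage of the tert-butyl ether (loss of isobutene from the silyloxonium ion), with transient silylation of the acid and the tertiary hydroxyl and methanolysis on work-up, frees the C3 carbinol without exposing the tertiary alcohol to protic acid.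

Step 18
Reactants: 24 (2R)-2-[1-(2-bromoprop-2-enyl)-7-hydroxy-3-[(1S)-1-hydroxyethyl]-7-methyloctahydroisobenzofuran-4-yl]propanoic acid
Product: 25 (2R)-2-[3-acetyl-1-(2-bromoprop-2-enyl)-7-hydroxy-7-methyloctahydroisobenzofuran-4-yl]propanoic acid
Conditions: Dess–Martin periodinane, NaHCO3, CH2Cl2, rt
Reagents that add atoms: none
Why: Dess–Martin oxidation converts the secondary carbinol into the C3 methyl ketone under buffered conditions that should not epimerise C2, the tertiary hydroxyl being inert.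

Step 19
Reactants: 25 (2R)-2-[3-acetyl-1-(2-bromoprop-2-enyl)-7-hydroxy-7-methyloctahydroisobenzofuran-4-yl]propanoic acid
Product: 26 (2R)-2-[1-(2-bromoprop-2-enyl)-7-hydroxy-3-[(2S)-2-hydroxybut-3-en-2-yl]-7-methyloctahydroisobenzofuran-4-yl]propanoic acid
Conditions: CH2=CHMgBr (4 equiv), THF, −78 °C
Reagents that add atoms: vinylmagnesium bromide, C=C[Mg]Br
Why: Chelation-controlled Grignard addition (Cram chelate between the oxolane oxygen and the ketone) delivers vinyl from the side of H2 and sets the tertiary C3 carbinol as 3S.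

Step 20
Reactants: 26 (2R)-2-[1-(2-bromoprop-2-enyl)-7-hydroxy-3-[(2S)-2-hydroxybut-3-en-2-yl]-7-methyloctahydroisobenzofuran-4-yl]propanoic acid
Product: 27 tricyclic C16–O–C3 lactone with C3 vinyl and C9 2-bromoallyl groups
Conditions: 2-methyl-6-nitrobenzoic anhydride, DMAP, Et3N, CH2Cl2, rt, high dilution
Reagents that add atoms: none
Why: Shiina lactonisation (mixed anhydride, DMAP acyl transfer) acylates the tertiary C3 hydroxyl with retention and closes the seven-membered lactone, the C11 hydroxyl being unable to reach the acid because it is trans to the C14 chain.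

Step 21
Reactants: 27 tricyclic C16–O–C3 lactone with C3 vinyl and C9 2-bromoallyl groups
Product: 29 C4 aldehyde lactone, via vicinal diol 28 (not isolated)
Conditions: OsO4 (2 mol%), NaIO4, 2,6-lutidine, dioxane/H2O, rt
Reagents that add atoms: osmium tetroxide, O=[Os](=O)(=O)=O; sodium periodate, [Na+].[O-]I(=O)(=O)=O
Why: Lemieux–Johnson cleavage of the monosubstituted vinyl group gives the C4 aldehyde, the electron-poor bromoalkene reacting much more slowly with OsO4.

Step 22
Reactants: 29 C4 aldehyde lactone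
Product: 31 (4R)-homoallylic alcohol, via diisopinocampheylborinate 30 (not isolated)
Conditions: (+)-Ipc2B(allyl), Et2O, −78 °C; then NaBO3·4H2O, THF/H2O
Reagents that add atoms: (+)-B-allyldiisopinocampheylborane, C=CCB([C@H]1C[C@H]2C[C@@H]([C@@H]1C)C2(C)C)[C@H]1C[C@H]2C[C@@H]([C@@H]1C)C2(C)C
Why: Brown allylboration through the closed chair transition state adds allyl under reagent control, the (+)-reagent being expected to attack the Re face of the aldehyde and set 4R, and mild perborate oxidation cleaves the borinate.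

Step 23
Reactants: 31 (4R)-homoallylic alcohol
Product: 32 C4 octanoate
Conditions: octanoyl chloride, pyridine, DMAP, CH2Cl2, rt
Reagents that add atoms: octanoyl chloride, CCCCCCCC(=O)Cl
Why: DMAP-catalysed acylation esterifies the secondary C4 alcohol while the tertiary C11 alcohol does not react.

Step 24
Reactants: 32 C4 octanoate
Product: 34 C6 aldehyde, via vicinal diol 33 (not isolated)
Conditions: OsO4 (2 mol%), NaIO4, 2,6-lutidine, dioxane/H2O, rt
Reagents that add atoms: osmium tetroxide, O=[Os](=O)(=O)=O; sodium periodate, [Na+].[O-]I(=O)(=O)=O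
Why: Lemieux–Johnson cleavage of the terminal alkene shortens the allyl group to the C6 aldehyde under buffered conditions that should avoid β-elimination of the octanoate.

Step 25
Reactants: 34 C6 aldehyde
Product: 35 6-O-debutanoyl derivative of the target (6R alcohol)
Conditions: CrCl2 (8 equiv), NiCl2 (2 mol%), DMSO, rt, 2 mM
Reagents that add atoms: none
Why: Nozaki–Hiyama–Kishi cyclisation (nickel insertion into the C–Br bond, transmetalation to chromium, addition to the aldehyde) closes the oxonane at C6–C7 and sets C6, the 6R alcohol being expected from addition to the less hindered aldehyde face in the ring-closing conformation, as in related 2-haloallyl/aldehyde oxonane closures.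

Step 26
Reactants: 35 6-O-debutanoyl derivative of the target
Product: 36 target
Conditions: (PrCO)2O, DMAP, Et3N, CH2Cl2, 0 °C
Reagents that add atoms: butyric anhydride, CCCC(=O)OC(=O)CCC
Why: DMAP-catalysed acylation of the allylic C6 alcohol gives the butanoate, the tertiary C11 alcohol remaining free.

Compound list
1 | O-tert-butyl-D-threonine, (2R,3S)-2-amino-3-tert-butoxybutanoic acid | C[C@H](OC(C)(C)C)[C@@H](N)C(=O)O | starting material
2 | (2R,3S)-2-acetoxy-3-tert-butoxybutanoic acid | C[C@H](OC(C)(C)C)[C@@H](OC(C)=O)C(=O)O | intermediate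
3 | methyl (2R,3S)-2-acetoxy-3-tert-butoxybutanoate | C[C@H](OC(C)(C)C)[C@@H](OC(C)=O)C(=O)OC | intermediate
4 | (5R)-5-[(1S)-1-tert-butoxyethyl]-4-hydroxyfuran-2(5H)-one | O=C1O[C@H]([C@H](C)OC(C)(C)C)C(O)=C1 | intermediate
5 | (2R)-2-[(1S)-1-tert-butoxyethyl]-5-oxo-2,5-dihydrofuran-3-yl trifluoromethanesulfonate | O=C1O[C@H]([C@H](C)OC(C)(C)C)C(OS(=O)(=O)C(F)(F)F)=C1 | intermediate
6 | tributyl(1-ethoxyvinyl)stannane | CCCC[Sn](CCCC)(CCCC)C(=C)OCC | starting material
7 | (5S)-5-[(1S)-1-tert-butoxyethyl]-4-(1-ethoxyvinyl)furan-2(5H)-one | O=C1O[C@H]([C@H](C)OC(C)(C)C)C(C(=C)OCC)=C1 | intermediate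
8 | methacrolein (2-methylprop-2-enal) | CC(=C)C=O | starting material
9 | 4-ethoxy-7-formyl-7-methyl-3-[(1S)-1-tert-butoxyethyl]-5,6,7,7a-tetrahydroisobenzofuran-1(3H)-one; new ring anti to the C2 side chain, formyl cis to C9 | O=C1O[C@H]([C@H](C)OC(C)(C)C)C2=C(OCC)CC[C@@](C)(C=O)[C@H]21 | intermediate
10 | 7-formyl-7-methyl-3-[(1S)-1-tert-butoxyethyl]hexahydroisobenzofuran-1,4-dione; cis-fused, H1 and H10 syn to the C2 side chain | O=C1O[C@H]([C@H](C)OC(C)(C)C)[C@H]2C(=O)CC[C@@](C)(C=O)[C@H]21 | intermediate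
11 | 7-formyl-7-methyl-1-oxo-3-[(1S)-1-tert-butoxyethyl]-1,3,3a,6,7,7a-hexahydroisobenzofuran-4-yl trifluoromethanesulfonate | O=C1O[C@H]([C@H](C)OC(C)(C)C)[C@H]2C(OS(=O)(=O)C(F)(F)F)=CC[C@@](C)(C=O)[C@H]21 | intermediate
12 | 7-(formyloxy)-7-methyl-1-oxo-3-[(1S)-1-tert-butoxyethyl]-1,3,3a,6,7,7a-hexahydroisobenzofuran-4-yl trifluoromethanesulfonate | O=C1O[C@H]([C@H](C)OC(C)(C)C)[C@H]2C(OS(=O)(=O)C(F)(F)F)=CC[C@@](C)(OC=O)[C@H]21 | intermediate
13 | methyl propiolate | C#CC(=O)OC | starting material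
14 | methyl 2-(tributylstannyl)acrylate | C=C(C(=O)OC)[Sn](CCCC)(CCCC)CCCC | intermediate
15 | methyl 2-[7-(formyloxy)-7-methyl-1-oxo-3-[(1S)-1-tert-butoxyethyl]-1,3,3a,6,7,7a-hexahydroisobenzofuran-4-yl]prop-2-enoate | O=C1O[C@H]([C@H](C)OC(C)(C)C)[C@H]2C(C(=C)C(=O)OC)=CC[C@@](C)(OC=O)[C@H]21 | intermediate
16 | seco diacid: ring-opened hydroxy acid of 17 (C9 carboxylic acid, C2 hydroxyl) | O[C@H]([C@H](C)OC(C)(C)C)[C@H]1C(C(=C)C(=O)O)=CC[C@@](C)(O)[C@H]1C(=O)O | intermediate
17 | 2-[7-hydroxy-7-methyl-1-oxo-3-[(1S)-1-tert-butoxyethyl]-1,3,3a,6,7,7a-hexahydroisobenzofuran-4-yl]prop-2-enoic acid | O=C1O[C@H]([C@H](C)OC(C)(C)C)[C@H]2C(C(=C)C(=O)O)=CC[C@@](C)(O)[C@H]21 | intermediate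
18 | (2R)-2-[7-hydroxy-7-methyl-1-oxo-3-[(1S)-1-tert-butoxyethyl]-1,3,3a,6,7,7a-hexahydroisobenzofuran-4-yl]propanoic acid | O=C1O[C@H]([C@H](C)OC(C)(C)C)[C@H]2C([C@@H](C)C(=O)O)=CC[C@@](C)(O)[C@H]21 | intermediate
19 | (2R)-2-[7-hydroxy-7-methyl-1-oxo-3-[(1S)-1-tert-butoxyethyl]octahydroisobenzofuran-4-yl]propanoic acid; H14 cis to the C11 hydroxyl | O=C1O[C@H]([C@H](C)OC(C)(C)C)[C@H]2[C@@H](CC[C@@](C)(O)[C@H]21)[C@@H](C)C(=O)O | intermediate
20 | (2R)-2-[1,7-dihydroxy-7-methyl-3-[(1S)-1-tert-butoxyethyl]octahydroisobenzofuran-4-yl]propanoic acid (lactol, anomers) | OC1O[C@H]([C@H](C)OC(C)(C)C)[C@H]2[C@@H](CC[C@@](C)(O)[C@H]21)[C@@H](C)C(=O)O | intermediate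
21 | (2-bromoallyl)trimethylsilane | C[Si](C)(C)CC(Br)=C | starting material
22 | (2R)-2-[1-(2-bromoprop-2-enyl)-7-hydroxy-7-methyl-3-[(1S)-1-tert-butoxyethyl]octahydroisobenzofuran-4-yl]propanoic acid; C8 and C3 cis on the oxolane | C=C(Br)C[C@@H]1O[C@H]([C@H](C)OC(C)(C)C)[C@H]2[C@@H](CC[C@@](C)(O)[C@H]21)[C@@H](C)C(=O)O | intermediate
23 | tris(trimethylsilyl) derivative of 24 (C3 silyl ether, C11 silyl ether, silyl ester) | C=C(Br)C[C@@H]1O[C@H]([C@H](C)O[Si](C)(C)C)[C@H]2[C@@H](CC[C@@](C)(O[Si](C)(C)C)[C@H]21)[C@@H](C)C(=O)O[Si](C)(C)C | intermediate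
24 | (2R)-2-[1-(2-bromoprop-2-enyl)-7-hydroxy-3-[(1S)-1-hydroxyethyl]-7-methyloctahydroisobenzofuran-4-yl]propanoic acid | C=C(Br)C[C@@H]1O[C@H]([C@H](C)O)[C@H]2[C@@H](CC[C@@](C)(O)[C@H]21)[C@@H](C)C(=O)O | intermediate
25 | (2R)-2-[3-acetyl-1-(2-bromoprop-2-enyl)-7-hydroxy-7-methyloctahydroisobenzofuran-4-yl]propanoic acid | C=C(Br)C[C@@H]1O[C@H](C(C)=O)[C@H]2[C@@H](CC[C@@](C)(O)[C@H]21)[C@@H](C)C(=O)O | intermediate
26 | (2R)-2-[1-(2-bromoprop-2-enyl)-7-hydroxy-3-[(2S)-2-hydroxybut-3-en-2-yl]-7-methyloctahydroisobenzofuran-4-yl]propanoic acid | C=C(Br)C[C@@H]1O[C@H]([C@@](C)(O)C=C)[C@H]2[C@@H](CC[C@@](C)(O)[C@H]21)[C@@H](C)C(=O)O | intermediate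
27 | tricyclic lactone (C16–O–C3 oxepanone fused to the hydroisobenzofuran) with 3-vinyl, 3-methyl, 11-hydroxy and 9-(2-bromoprop-2-enyl) groups | C=C(Br)C[C@@H]2O[C@H]3[C@H]4[C@@H](CC[C@@](C)(O)[C@H]42)[C@@H](C)C(=O)O[C@@]3(C)C=C | intermediate
28 | vicinal diol from dihydroxylation of the vinyl group of 27 | C=C(Br)C[C@@H]2O[C@H]3[C@H]4[C@@H](CC[C@@](C)(O)[C@H]42)[C@@H](C)C(=O)O[C@@]3(C)C(O)CO | intermediate
29 | C4 aldehyde lactone (3-formyl analogue of 27) | C=C(Br)C[C@@H]2O[C@H]3[C@H]4[C@@H](CC[C@@](C)(O)[C@H]42)[C@@H](C)C(=O)O[C@@]3(C)C=O | intermediate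
30 | diisopinocampheylborinate of 31 | C=C(Br)C[C@@H]2O[C@H]3[C@H]4[C@@H](CC[C@@](C)(O)[C@H]42)[C@@H](C)C(=O)O[C@@]3(C)[C@H](OB([C@H]5C[C@H]6C[C@@H]([C@@H]5C)C6(C)C)[C@H]5C[C@H]6C[C@@H]([C@@H]5C)C6(C)C)CC=C | intermediate
31 | (4R)-homoallylic alcohol: 3-[(1R)-1-hydroxybut-3-enyl] lactone | C=C(Br)C[C@@H]2O[C@H]3[C@H]4[C@@H](CC[C@@](C)(O)[C@H]42)[C@@H](C)C(=O)O[C@@]3(C)[C@H](O)CC=C | intermediate
32 | C4 octanoate of 31 | C=C(Br)C[C@@H]2O[C@H]3[C@H]4[C@@H](CC[C@@](C)(O)[C@H]42)[C@@H](C)C(=O)O[C@@]3(C)[C@H](OC(=O)CCCCCCC)CC=C | intermediate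
33 | vicinal diol from dihydroxylation of the terminal alkene of 32 | C=C(Br)C[C@@H]2O[C@H]3[C@H]4[C@@H](CC[C@@](C)(O)[C@H]42)[C@@H](C)C(=O)O[C@@]3(C)[C@H](OC(=O)CCCCCCC)CC(O)CO | intermediate
34 | C6 aldehyde (C4 octanoate, C9 2-bromoprop-2-enyl) | C=C(Br)C[C@@H]2O[C@H]3[C@H]4[C@@H](CC[C@@](C)(O)[C@H]42)[C@@H](C)C(=O)O[C@@]3(C)[C@H](OC(=O)CCCCCCC)CC=O | intermediate
35 | 6-O-debutanoyl derivative of the target (6R allylic alcohol) | C=C1C[C@@H]2O[C@H]3[C@H]4[C@@H](CC[C@@](C)(O)[C@H]42)[C@@H](C)C(=O)O[C@@]3(C)[C@H](OC(=O)CCCCCCC)C[C@H]1O | intermediate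
36 | target | C=C1C[C@@H]2O[C@H]3[C@H]4[C@@H](CC[C@@](C)(O)[C@H]42)[C@@H](C)C(=O)O[C@@]3(C)[C@H](OC(=O)CCCCCCC)C[C@H]1OC(=O)CCC | target

Total step count: 26. Longest linear sequence: 25 steps (steps 1–9 and 11–26, from 1); step 10 is a one-step side branch.

Steps most likely to fail

Step 6. The cycloaddition of the push–pull diene may be slow relative to polymerisation of the enal, and the formyl group may prefer the exo orientation, which would deliver the wrong C11 epimer. The fallback sets out from 7 and comes back at 17. Diene 7 is combined with 2-acetoxyacrolein, for which that same exo-formyl preference places the acyloxy group endo and therefore cis to C9, to give the acetoxy aldehyde adduct F1. The aldehyde is turned into the C11 methyl group through the tosylhydrazone F2 (TsNHNH2) and its reduction with catecholborane and NaOAc to the acetoxy enol ether F3. Acid hydrolysis as in step 7 gives the keto acetate F4, enol triflation as in step 8 gives the triflate F5, Stille coupling with 14 as in step 11 gives the acrylate F6, and the saponification of step 12 removes the acetate and gives 17.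

Step 20. Acylation of the hindered tertiary allylic alcohol may be slower than ionisation of that alcohol or oligomerisation of the activated acid. The fallback sets out from 25 and comes back at 29, forming the C3–O bond by electrophilic cyclisation instead of acyl transfer. Wittig methylenation of 25 (Ph3P=CH2 in excess) gives the isopropenyl acid F7. Iodolactonisation (I2, NaHCO3, MeCN) with attack of the carboxylate on the tertiary alkene carbon gives the iodomethyl lactone F8; the C3 configuration would have to be secured in this ring closure. Kornblum oxidation (AgBF4, DMSO, then Et3N) gives aldehyde 29.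

Step 25. Insertion into the alkenyl bromide may be slow, and the addition to the aldehyde may show poor facial selectivity at C6. The fallback sets out from 34 and comes back at 36, setting C6 by SN2 inversion instead of by the ring closure. If the cyclisation gives mainly the 6-epimeric alcohol F9, Mitsunobu esterification with butanoic acid (PPh3, diisopropyl azodicarboxylate) inverts C6 and gives 36 directly.

Further compounds
F1 | step 6 | 7-acetoxy-4-ethoxy-7-formyl-3-[(1S)-1-tert-butoxyethyl]-5,6,7,7a-tetrahydroisobenzofuran-1(3H)-one (acetoxy cis to C9) | O=C1O[C@H]([C@H](C)OC(C)(C)C)C2=C(OCC)CC[C@@](C=O)(OC(C)=O)[C@H]21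
F2 | step 6 | tosylhydrazone of F1 | O=C1O[C@H]([C@H](C)OC(C)(C)C)C2=C(OCC)CC[C@@](C=NNS(=O)(=O)c3ccc(C)cc3)(OC(C)=O)[C@H]21
F3 | step 6 | 7-acetoxy-4-ethoxy-7-methyl-3-[(1S)-1-tert-butoxyethyl]-5,6,7,7a-tetrahydroisobenzofuran-1(3H)-one | O=C1O[C@H]([C@H](C)OC(C)(C)C)C2=C(OCC)CC[C@@](C)(OC(C)=O)[C@H]21
F4 | step 6 | 7-acetoxy-7-methyl-3-[(1S)-1-tert-butoxyethyl]hexahydroisobenzofuran-1,4-dione (cis-fused) | O=C1O[C@H]([C@H](C)OC(C)(C)C)[C@H]2C(=O)CC[C@@](C)(OC(C)=O)[C@H]21
F5 | step 6 | 7-acetoxy-7-methyl-1-oxo-3-[(1S)-1-tert-butoxyethyl]-1,3,3a,6,7,7a-hexahydroisobenzofuran-4-yl trifluoromethanesulfonate | O=C1O[C@H]([C@H](C)OC(C)(C)C)[C@H]2C(OS(=O)(=O)C(F)(F)F)=CC[C@@](C)(OC(C)=O)[C@H]21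
F6 | step 6 | methyl 2-[7-acetoxy-7-methyl-1-oxo-3-[(1S)-1-tert-butoxyethyl]-1,3,3a,6,7,7a-hexahydroisobenzofuran-4-yl]prop-2-enoate | O=C1O[C@H]([C@H](C)OC(C)(C)C)[C@H]2C(C(=C)C(=O)OC)=CC[C@@](C)(OC(C)=O)[C@H]21
F7 | step 20 | (2R)-2-[1-(2-bromoprop-2-enyl)-7-hydroxy-7-methyl-3-(prop-1-en-2-yl)octahydroisobenzofuran-4-yl]propanoic acid | C=C(Br)C[C@@H]1O[C@H](C(C)=C)[C@H]2[C@@H](CC[C@@](C)(O)[C@H]21)[C@@H](C)C(=O)O
F8 | step 20 | 3-(iodomethyl) analogue of lactone 27 | C=C(Br)C[C@@H]2O[C@H]3[C@H]4[C@@H](CC[C@@](C)(O)[C@H]42)[C@@H](C)C(=O)O[C@@]3(C)CI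
F9 | step 25 | 6-epimer of 35 (6S allylic alcohol) | C=C1C[C@@H]2O[C@H]3[C@H]4[C@@H](CC[C@@](C)(O)[C@H]42)[C@@H](C)C(=O)O[C@@]3(C)[C@H](OC(=O)CCCCCCC)C[C@@H]1O
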